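**Strategy.** The route rests on the C9–C10 bond: the C9 carbinol and the C10 methine sit next to C11 of ring A, so this bond is that of a homoallylic alcohol. A single chromium-mediated allylation of the C9 aldehyde by a C11 bromomethyl group, with allylic transposition, closes the ten-membered ring B, sets C9 and C10 and leaves C11 as a methylene for later reduction to the methyl group. The precursor is a 4,4-disubstituted cyclohexa-2,5-dienone (C12 ketone) carrying the bromomethyl group on C11 and, through C1–C2, the acetoxy chain that ends in the lactone-bound α-hydroxy aldehyde; it is assembled from a ring A fragment and a lactone fragment by a C4–C5 coupling.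

Key step: step 22

Numbering: atom numbers are those of the target; ring A = C1, C10, C11, C12, C13, C14; ring B = C1 to C10; ring C = O, C7, C8, C17, C19; C20 = the carbon on C11.

Assumption: the (S,S)-salen chromium catalyst is taken to give the (S) centre at C1 and (+)-MIB the (R) carbinol at C2; should either sense of induction be the reverse, the mirror-image catalyst or ligand is used.

**Ring A fragment**

Step 1
Reactants: 1 methacrolein; 2 (E)-1-(dimethylamino)-3-(tert-butyldimethylsilyloxy)buta-1,3-diene
Product: 4 (S)-1-methyl-4-oxocyclohex-2-ene-1-carbaldehyde, via endo cycloadduct 3 (not isolated)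
Conditions: (S,S)-(salen)CrSbF6 (5 mol %; salen = N,N′-bis(3,5-di-tert-butylsalicylidene)cyclohexane-1,2-diamine dianion), 4 Å MS, CH2Cl2, −40 °C; then 1 M HCl, THF, 0 °C
Reagents that add atoms: none
Why: Catalytic asymmetric Diels–Alder reaction in which the chiral salen complex of trivalent chromium binds the enal and shields one face, so that the quaternary C1 is set (S); acid then hydrolyses the silyl enol ether and eliminates dimethylamine to an enone whose only double bond is C10=C11.

Step 2
Reactants: 4 (S)-1-methyl-4-oxocyclohex-2-ene-1-carbaldehyde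
Product: 5 (S)-3-iodo-1-methyl-4-oxocyclohex-2-ene-1-carbaldehyde
Conditions: I2, pyridine, CH2Cl2, 0 °C → rt
Reagents that add atoms: iodine, II
Why: α-Iodination of an enone by reversible conjugate addition of pyridine, iodination of the enolate and elimination; since only the C10=C11 arm is unsaturated at this stage the halogen can enter only at C11, which fixes the place of the later bromomethyl group relative to the C1 stereocentre (a symmetric 4,4-disubstituted dienone could not be functionalised selectively at C11 over C13).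

Step 3
Reactants: 5 (S)-3-iodo-1-methyl-4-oxocyclohex-2-ene-1-carbaldehyde; 6 (tributylstannyl)methanol
Product: 7 (S)-3-(hydroxymethyl)-1-methyl-4-oxocyclohex-2-ene-1-carbaldehyde
Conditions: Pd(PPh3)4 (5 mol %), 1,4-dioxane, 80 °C
Reagents that add atoms: none
Why: Stille coupling of the alkenyl iodide with the hydroxymethylstannane, a known entry to 2-(hydroxymethyl)enones that tolerates the aldehyde and introduces C20.

Step 4
Reactants: 7 (S)-3-(hydroxymethyl)-1-methyl-4-oxocyclohex-2-ene-1-carbaldehyde
Product: 8 (S)-3-[(tert-butyldiphenylsilyloxy)methyl]-1-methyl-4-oxocyclohex-2-ene-1-carbaldehyde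
Conditions: tert-butyldiphenylsilyl chloride, imidazole, CH2Cl2, 0 °C
Reagents that add atoms: tert-butyldiphenylsilyl chloride, CC(C)(C)[Si](Cl)(c1ccccc1)c1ccccc1
Why: Silylation of the primary alcohol; this silyl ether survives the IBX step and the later acidic methanolysis and is removed by fluoride in step 20.

Step 5
Reactants: 8 (S)-3-[(tert-butyldiphenylsilyloxy)methyl]-1-methyl-4-oxocyclohex-2-ene-1-carbaldehyde
Product: 9 (S)-2-[(tert-butyldiphenylsilyloxy)methyl]-4-[(R)-1-hydroxyprop-2-en-1-yl]-4-methylcyclohex-2-en-1-one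
Conditions: Zn(CH=CH2)2 (2 equiv, made from CH2=CHMgBr and ZnCl2), (+)-MIB (3-exo-morpholinoisoborneol, 10 mol %), toluene/hexane, −20 → 0 °C; aq. NH4Cl
Reagents that add atoms: divinylzinc, C=C[Zn]C=C
Why: Amino-alcohol-catalysed addition of a diorganozinc to an aldehyde, chemoselective over the enone, in which the ligand and not the substrate controls the face (the two ring arms on the quaternary C1 give little bias) and sets C2 as (R); the vinyl group supplies C3 and C4.

Step 6
Reactants: 9 (S)-2-[(tert-butyldiphenylsilyloxy)methyl]-4-[(R)-1-hydroxyprop-2-en-1-yl]-4-methylcyclohex-2-en-1-one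
Product: 10 (R)-1-[(S)-3-[(tert-butyldiphenylsilyloxy)methyl]-1-methyl-4-oxocyclohex-2-en-1-yl]prop-2-en-1-yl acetate
Conditions: Ac2O, pyridine, DMAP (cat.), CH2Cl2, 0 °C → rt
Reagents that add atoms: acetic anhydride, CC(=O)OC(C)=O
Why: Acylation of the secondary alcohol installs the C2 acetate of the target early, so that no protecting group is needed at C2.

Step 7
Reactants: 10 (R)-1-[(S)-3-[(tert-butyldiphenylsilyloxy)methyl]-1-methyl-4-oxocyclohex-2-en-1-yl]prop-2-en-1-yl acetate
Product: 11 (R)-1-[(S)-3-[(tert-butyldiphenylsilyloxy)methyl]-1-methyl-4-oxocyclohexa-2,5-dien-1-yl]prop-2-en-1-yl acetate (ring A fragment)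
Conditions: IBX (2.5 equiv), DMSO/fluorobenzene, 70 °C
Reagents that add atoms: none
Why: IBX dehydrogenation of a ketone through its enol; C13 is the only enolisable position, so the new double bond is C13=C14 and the cross-conjugated dienone is obtained with C11 already distinguished from C13 and C1 still stereogenic.

**Lactone fragment**

Step 8
Reactants: 12 but-2-yn-1-ol
Product: 14 (Z)-3-iodobut-2-en-1-ol, via cyclic alkenylaluminate 13 (not isolated)
Conditions: NaAlH2(OCH2CH2OCH3)2, Et2O/THF, 0 °C → rt; then I2, THF, −78 → 0 °C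
Reagents that add atoms: iodine, II
Why: Hydroxyl-directed trans-hydroalumination of the propargylic alcohol places aluminium on C5 in a five-membered aluminate, and iodinolysis with retention gives the iodoalkene with iodine cis to the CH2OH carbon (C7), which is the C4/C7 cis geometry of the target.

Step 9
Reactants: 14 (Z)-3-iodobut-2-en-1-ol; 15 ethyl (triphenylphosphoranylidene)acetate
Product: 17 ethyl (2E,4Z)-5-iodohexa-2,4-dienoate, via (Z)-3-iodobut-2-enal 16 (not isolated)
Conditions: MnO2 (15 equiv), 15 (1.3 equiv), CH2Cl2, rt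
Reagents that add atoms: none
Why: Allylic oxidation by MnO2 with Wittig olefination in the same flask; the stabilised ylide gives the (E)-enoate and traps the isomerisation-prone (Z)-iodoenal as it forms.

Step 10
Reactants: 17 ethyl (2E,4Z)-5-iodohexa-2,4-dienoate
Product: 18 (2E,4Z)-5-iodohexa-2,4-dien-1-ol
Conditions: iBu2AlH (2.2 equiv), CH2Cl2, −78 °C; aq. potassium sodium tartrate
Reagents that add atoms: none
Why: 1,2-Reduction of the conjugated ester by the aluminium hydride gives the allylic alcohol (C9) without touching the iodoalkene.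

Step 11
Reactants: 18 (2E,4Z)-5-iodohexa-2,4-dien-1-ol
Product: 19 [(2R,3R)-3-[(Z)-2-iodoprop-1-en-1-yl]oxiran-2-yl]methanol
Conditions: Ti(OiPr)4 (10 mol %), D-(−)-diethyl tartrate (12 mol %), t-BuOOH, 4 Å MS, CH2Cl2, −20 °C
Reagents that add atoms: tert-butyl hydroperoxide, CC(C)(C)OO
Why: Sharpless asymmetric epoxidation acts only on the double bond allylic to the hydroxyl (the iodoalkene is remote and electron-poor), and the D-tartrate ligand delivers oxygen to the face that gives the (2R,3R)-epoxide, the source of the C7 configuration.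

Step 12
Reactants: 19 [(2R,3R)-3-[(Z)-2-iodoprop-1-en-1-yl]oxiran-2-yl]methanol; 20 acrylic acid
Product: 21 (2R,3S,4Z)-1,2-dihydroxy-5-iodohex-4-en-3-yl acrylate
Conditions: Ti(OiPr)4 (1.5 equiv), 20 (1.5 equiv), CH2Cl2, 0 °C → rt
Reagents that add atoms: none
Why: Titanium-assisted opening of a 2,3-epoxy alcohol by a carboxylic acid at C3 (here C7, which is also allylic) proceeds by SN2 with inversion, so C7 receives its oxygen in the (S) configuration of the target and already carries the acrylate that will become C17 to C19.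

Step 13
Reactants: 21 (2R,3S,4Z)-1,2-dihydroxy-5-iodohex-4-en-3-yl acrylate
Product: 22 (2R,3S,4Z)-2-hydroxy-5-iodo-1-(triethylsilyloxy)hex-4-en-3-yl acrylate
Conditions: Et3SiCl (1.05 equiv), imidazole, CH2Cl2, −40 °C
Reagents that add atoms: chlorotriethylsilane, CC[Si](CC)(CC)Cl
Why: Silylation at low temperature takes the primary C9 hydroxyl ahead of the hindered secondary one and leaves no time for acyl migration.

Step 14
Reactants: 22 (2R,3S,4Z)-2-hydroxy-5-iodo-1-(triethylsilyloxy)hex-4-en-3-yl acrylate
Product: 23 (3S,4Z)-5-iodo-2-oxo-1-(triethylsilyloxy)hex-4-en-3-yl acrylate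
Conditions: DMP (1,1,1-triacetoxy-1,1-dihydro-1,2-benziodoxol-3(1H)-one), NaHCO3, CH2Cl2, 0 °C → rt
Reagents that add atoms: none
Why: Buffered periodinane oxidation turns the C8 alcohol into the ketone under conditions too mild to enolise the acidic C7 position.

Step 15
Reactants: 23 (3S,4Z)-5-iodo-2-oxo-1-(triethylsilyloxy)hex-4-en-3-yl acrylate
Product: 25 (3R,4R,5S)-4-hydroxy-5-[(Z)-2-iodoprop-1-en-1-yl]-3-methyl-4-[(triethylsilyloxy)methyl]oxolan-2-one (lactone fragment), via copper enolate 24 (not isolated)
Conditions: [(Ph3P)CuH]6 (0.4 equiv), toluene, −40 → 0 °C; aq. NH4Cl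
Reagents that add atoms: none
Why: Reductive aldol cyclisation: conjugate hydride transfer from [(Ph3P)CuH]6 to the acrylate gives a (Z)-enolate that adds to the neighbouring C8 ketone through a closed chair transition state, which places the C17 methyl cis to the new C8 hydroxyl, while the bulky CH2OSiEt3 group on C8 takes the face opposite to the alkenyl group on C7.

**Union and precursor**

Step 16
Reactants: 11 ring A fragment; 25 lactone fragment
Product: 27 coupled dienol (1S,2R,5Z,7S,8R,17R; both C12 epimers): ring A cyclohexa-2,5-dien-1-ol with C20 silyl ether and C2 acetate joined through C3–C4 to the (5Z)-alkene and the lactone bearing C8–OH and C9–OSiEt3, via alkylborane 26 (not isolated)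
Conditions: 11 (1.3 equiv), 9-BBN (3 equiv), THF, 0 °C → rt; then H2O, 25, PdCl2(dppf) (10 mol %), AsPh3, Cs2CO3, DMF, rt
Reagents that add atoms: none
Why: Anti-Markovnikov hydroboration of the vinyl group puts boron on C4 and the B-alkyl Suzuki–Miyaura coupling with the (Z)-iodoalkene forms C4–C5 with retention of the double-bond geometry; 9-BBN also reduces the dienone carbonyl in the 1,2 sense, which is accepted and reversed in step 17, and no stereocentre of the target is created.

Step 17
Reactants: 27 coupled dienol
Product: 28 coupled dienone (1S,2R,5Z,7S,8R,17R) with C12 ketone, C20 silyl ether, C2 acetate, C8–OH and C9–OSiEt3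
Conditions: MnO2 (20 equiv), CH2Cl2, rt (crude 27, no silica)
Reagents that add atoms: none
Why: MnO2 oxidises the doubly allylic C12 alcohol back to the dienone and cannot touch the tertiary C8 hydroxyl; the acid-sensitive dienol is not purified.

Step 18
Reactants: 28 coupled dienone
Product: 29 C8,C9-diol (1S,2R,5Z,7S,8R,17R) with C20 silyl ether intact
Conditions: PPTS (0.2 equiv), MeOH/CH2Cl2, 0 °C
Reagents that add atoms: none
Why: Acid-catalysed methanolysis removes the triethylsilyl ether, while the tert-butyldiphenylsilyl ether, the acetate and the lactone are stable under these conditions.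

Step 19
Reactants: 29 C8,C9-diol
Product: 30 C9 aldehyde (1S,2R,5Z,7S,8S,17R) with C8–OH and C20 silyl ether
Conditions: TEMPO (0.2 equiv), PhI(OAc)2 (1.3 equiv), CH2Cl2, rt
Reagents that add atoms: none
Why: Oxoammonium oxidation is selective for the primary alcohol of the diol; the tertiary C8 hydroxyl is inert and the quaternary α-carbon cannot epimerise.

Step 20
Reactants: 30 C9 aldehyde
Product: 31 C20 allylic alcohol (1S,2R,5Z,7S,8S,17R) with C12 dienone and C9 aldehyde
Conditions: HF·pyridine, pyridine, THF, 0 °C → rt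
Reagents that add atoms: none
Why: Buffered fluoride cleaves the primary silyl ether without the strong acid that would trigger a dienone–phenol rearrangement, and the acetate, lactone and aldehyde persist.

Step 21
Reactants: 31 C20 allylic alcohol
Product: 33 cyclisation precursor (1S,2R,5Z,7S,8S,17R): 2-(bromomethyl)cyclohexa-2,5-dienone joined through C1 and the C2 acetate chain to the lactone bearing C8–OH and the C9 aldehyde, via allylic mesylate 32 (not isolated)
Conditions: MsCl, Et3N, CH2Cl2, −30 °C; then LiBr, THF, 0 °C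
Reagents that add atoms: lithium bromide, [Li+].[Br-]
Why: Sulfonylation of the primary allylic alcohol (the tertiary hydroxyl does not react at this temperature) and SN2 displacement by bromide give the allylic bromide last, when it is needed; a phosphine/CBr4 bromination is avoided because it would olefinate the aldehyde.

**Key step and completion**

Step 22
Reactants: 33 cyclisation precursor
Product: 35 ring-B-closed alcohol (1S,2R,5Z,7S,8R,9R,10R,17R) with C9–OH, C11 exocyclic methylene and C12 ketone, via allylchromium dichloride 34 (not isolated)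
Conditions: CrCl2 (8 equiv), THF, rt, slow addition of 33 to 0.003 M
Reagents that add atoms: none
Why: Two equivalents of CrCl2 (divalent chromium) reduce the allylic C–Br bond by successive one-electron transfers to an allyl species of trivalent chromium bound at the exocyclic methylene, which adds to the C9 aldehyde through C10 with allylic transposition in a closed six-membered chair transition state, as in Nozaki–Hiyama allylations with 2-(bromomethyl)acrylates and 2-(bromomethyl)enones that have closed ten-membered carbocycles. Ring B is closed by a ten-membered exo-trig carbonyl addition in which the C10=C11 bond moves out of the new ring to become the C11 methylene. C10 is set by the face of the dienone that the tether can reach: the chain leaves C1 through C2 on one face, and the rigid (Z)-alkene and lactone are expected to let C9 reach C10 only from the opposite face (that of the C1 methyl), which gives the trans ring fusion. C9 is set by the chair, in which the ring-fixed geometry of the allyl unit (C1 trans to the CH2Cr group) and an equatorial C8 substituent on the aldehyde give the anti relationship between the C9 oxygen and the C10–C1 bond. The step needs reaction at C10 and not at the methylene, which 2-acyl-substituted allylchromium reagents show reliably; chemoselectivity for the aldehyde over dienone, acetate, lactone and tertiary alcohol, which the mild oxophilic organochromium provides; and ring closure over oligomerisation, which high dilution secures.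

Step 23
Reactants: 35 ring-B-closed alcohol
Product: 36 C2,C9-diacetate (1S,2R,5Z,7S,8S,9R,10R,17R) with C11 methylene and C12 ketone
Conditions: Ac2O, pyridine, DMAP (cat.), CH2Cl2, 0 °C
Reagents that add atoms: acetic anhydride, CC(=O)OC(C)=O
Why: Acylation takes the secondary C9 hydroxyl and not the tertiary C8 one, and it is done before the conjugate reduction so that no base meets the epimerisable C11 ketone later.

Step 24
Reactants: 36 C2,C9-diacetate
Product: 38 C11-methyl enone (1S,2R,5Z,7S,8S,9R,10S,11R,17R) with C12 ketone and C13=C14, via copper dienolate 37 (not isolated)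
Conditions: [(Ph3P)CuH]6 (0.2 equiv, 1.2 equiv hydride), toluene, −40 °C; then sat. aq. NH4Cl, −40 °C
Reagents that add atoms: none
Why: Conjugate reduction by [(Ph3P)CuH]6 delivers hydride to the unhindered exocyclic methylene (C14, next to the quaternary C1, reacts far more slowly), and kinetic protonation of the enolate on the face opposite to the C1 methyl and the C9 substituent gives the 11R methyl epimer.

Step 25
Reactants: 38 C11-methyl enone
Product: 39 12-epi alcohol (1S,2R,5Z,7S,8S,9R,10S,11R,12S,17R)
Conditions: NaBH4, CeCl3·7H2O, MeOH, −78 °C, used at once after step 24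
Reagents that add atoms: none
Why: Luche 1,2-reduction of the enone, in which hydride is expected to enter C12 from the open face opposite to the C1 methyl, the C11 methyl and the C9 substituent and so to give the C12 epimer of the target, which is why an inversion follows.

Step 26
Reactants: 39 12-epi alcohol
Product: 40 C12 chloroacetate (1S,2R,5Z,7S,8S,9R,10S,11R,12R,17R)
Conditions: ClCH2CO2H, PPh3, diisopropyl azodicarboxylate, toluene, 0 °C → rt
Reagents that add atoms: chloroacetic acid, OC(=O)CCl
Why: Mitsunobu reaction, an SN2 displacement of the activated secondary allylic alcohol by chloroacetate with inversion, in which the nucleophile enters along the open face, C14 is too hindered for SN2′ attack and the tertiary C8 hydroxyl does not react.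

Step 27
Reactants: 40 C12 chloroacetate
Product: 41 target CNP0222085.1 (1S,2R,5Z,7S,8S,9R,10S,11R,12R,17R)
Conditions: thiourea, NaHCO3, EtOH, 50 °C
Reagents that add atoms: none
Why: S-Alkylation of thiourea by the chloroacetate and cyclisation release the C12 alcohol under near-neutral conditions that leave the two acetates and the lactone intact.

**Compound list**

1 | methacrolein | CC(=C)C=O | starting material
2 | (E)-1-(dimethylamino)-3-(tert-butyldimethylsilyloxy)buta-1,3-diene | CN(C)/C=C/C(=C)O[Si](C)(C)C(C)(C)C | starting material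
3 | (1S,2R)-4-(tert-butyldimethylsilyloxy)-2-(dimethylamino)-1-methylcyclohex-3-ene-1-carbaldehyde (endo cycloadduct) | O=C[C@]1(C)[C@H](N(C)C)C=C(O[Si](C)(C)C(C)(C)C)CC1 | intermediate
4 | (S)-1-methyl-4-oxocyclohex-2-ene-1-carbaldehyde | O=C[C@]1(C)C=CC(=O)CC1 | intermediate
5 | (S)-3-iodo-1-methyl-4-oxocyclohex-2-ene-1-carbaldehyde | O=C[C@]1(C)C=C(I)C(=O)CC1 | intermediate
6 | (tributylstannyl)methanol | CCCC[Sn](CCCC)(CCCC)CO | starting material
7 | (S)-3-(hydroxymethyl)-1-methyl-4-oxocyclohex-2-ene-1-carbaldehyde | O=C[C@]1(C)C=C(CO)C(=O)CC1 | intermediate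
8 | (S)-3-[(tert-butyldiphenylsilyloxy)methyl]-1-methyl-4-oxocyclohex-2-ene-1-carbaldehyde | O=C[C@]1(C)C=C(CO[Si](c2ccccc2)(c2ccccc2)C(C)(C)C)C(=O)CC1 | intermediate
9 | (S)-2-[(tert-butyldiphenylsilyloxy)methyl]-4-[(R)-1-hydroxyprop-2-en-1-yl]-4-methylcyclohex-2-en-1-one | C=C[C@@H](O)[C@]1(C)C=C(CO[Si](c2ccccc2)(c2ccccc2)C(C)(C)C)C(=O)CC1 | intermediate
10 | (R)-1-[(S)-3-[(tert-butyldiphenylsilyloxy)methyl]-1-methyl-4-oxocyclohex-2-en-1-yl]prop-2-en-1-yl acetate | C=C[C@@H](OC(C)=O)[C@]1(C)C=C(CO[Si](c2ccccc2)(c2ccccc2)C(C)(C)C)C(=O)CC1 | intermediate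
11 | (R)-1-[(S)-3-[(tert-butyldiphenylsilyloxy)methyl]-1-methyl-4-oxocyclohexa-2,5-dien-1-yl]prop-2-en-1-yl acetate (ring A fragment) | C=C[C@@H](OC(C)=O)[C@]1(C)C=C(CO[Si](c2ccccc2)(c2ccccc2)C(C)(C)C)C(=O)C=C1 | intermediate
12 | but-2-yn-1-ol | CC#CCO | starting material
13 | sodium 2,2-bis(2-methoxyethoxy)-3-methyl-2,5-dihydro-1,2-oxaluminol-2-uide (cyclic alkenylaluminate) | CC1=CCO[Al-]1(OCCOC)OCCOC.[Na+] | intermediate
14 | (Z)-3-iodobut-2-en-1-ol | C/C(I)=C/CO | intermediate
15 | ethyl (triphenylphosphoranylidene)acetate | CCOC(=O)C=P(c1ccccc1)(c1ccccc1)c1ccccc1 | starting material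
16 | (Z)-3-iodobut-2-enal | C/C(I)=C/C=O | intermediate
17 | ethyl (2E,4Z)-5-iodohexa-2,4-dienoate | I/C(C)=C\C=C\C(=O)OCC | intermediate
18 | (2E,4Z)-5-iodohexa-2,4-dien-1-ol | I/C(C)=C\C=C\CO | intermediate
19 | [(2R,3R)-3-[(Z)-2-iodoprop-1-en-1-yl]oxiran-2-yl]methanol | OC[C@H]1O[C@@H]1/C=C(/C)I | intermediate
20 | acrylic acid | C=CC(=O)O | starting material
21 | (2R,3S,4Z)-1,2-dihydroxy-5-iodohex-4-en-3-yl acrylate | C=CC(=O)O[C@@H](/C=C(/C)I)[C@H](O)CO | intermediate
22 | (2R,3S,4Z)-2-hydroxy-5-iodo-1-(triethylsilyloxy)hex-4-en-3-yl acrylate | C=CC(=O)O[C@@H](/C=C(/C)I)[C@H](O)CO[Si](CC)(CC)CC | intermediate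
23 | (3S,4Z)-5-iodo-2-oxo-1-(triethylsilyloxy)hex-4-en-3-yl acrylate | C=CC(=O)O[C@@H](/C=C(/C)I)C(=O)CO[Si](CC)(CC)CC | intermediate
24 | copper (Z)-enolate formed from 23 by hydride addition to the acrylate | C/C=C(\O[Cu])O[C@@H](/C=C(/C)I)C(=O)CO[Si](CC)(CC)CC | intermediate
25 | (3R,4R,5S)-4-hydroxy-5-[(Z)-2-iodoprop-1-en-1-yl]-3-methyl-4-[(triethylsilyloxy)methyl]oxolan-2-one (lactone fragment) | I/C(C)=C\[C@@H]1OC(=O)[C@H](C)[C@@]1(O)CO[Si](CC)(CC)CC | intermediate
26 | C4 B-alkyl-9-borabicyclo[3.3.1]nonane of 11 with the C12 oxygen as its borinate | CC(C)(C)[Si](c1ccccc1)(c1ccccc1)OCC1=C[C@](C)(C=CC1OB1C2CCCC1CCC2)[C@H](OC(C)=O)CCB1C2CCCC1CCC2 | intermediate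
27 | coupled dienol (1S,2R,5Z,7S,8R,17R; C12 epimers) | CC(C)(C)[Si](c1ccccc1)(c1ccccc1)OCC1=C[C@](C)(C=CC1O)[C@H](OC(C)=O)CC/C(C)=C\[C@@H]2OC(=O)[C@H](C)[C@@]2(O)CO[Si](CC)(CC)CC | intermediate
28 | coupled dienone (1S,2R,5Z,7S,8R,17R) | CC(C)(C)[Si](c1ccccc1)(c1ccccc1)OCC1=C[C@](C)(C=CC1=O)[C@H](OC(C)=O)CC/C(C)=C\[C@@H]2OC(=O)[C@H](C)[C@@]2(O)CO[Si](CC)(CC)CC | intermediate
29 | C8,C9-diol (1S,2R,5Z,7S,8R,17R) | CC(C)(C)[Si](c1ccccc1)(c1ccccc1)OCC1=C[C@](C)(C=CC1=O)[C@H](OC(C)=O)CC/C(C)=C\[C@@H]2OC(=O)[C@H](C)[C@@]2(O)CO | intermediate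
30 | C9 aldehyde with C20 silyl ether (1S,2R,5Z,7S,8S,17R) | CC(C)(C)[Si](c1ccccc1)(c1ccccc1)OCC1=C[C@](C)(C=CC1=O)[C@H](OC(C)=O)CC/C(C)=C\[C@@H]2OC(=O)[C@H](C)[C@@]2(O)C=O | intermediate
31 | C20 allylic alcohol with C9 aldehyde (1S,2R,5Z,7S,8S,17R) | OCC1=C[C@](C)(C=CC1=O)[C@H](OC(C)=O)CC/C(C)=C\[C@@H]2OC(=O)[C@H](C)[C@@]2(O)C=O | intermediate
32 | C20 allylic mesylate of 31 | CS(=O)(=O)OCC1=C[C@](C)(C=CC1=O)[C@H](OC(C)=O)CC/C(C)=C\[C@@H]2OC(=O)[C@H](C)[C@@]2(O)C=O | intermediate
33 | cyclisation precursor: 2-(bromomethyl)dienone with lactone-bound α-hydroxy aldehyde (1S,2R,5Z,7S,8S,17R) | BrCC1=C[C@](C)(C=CC1=O)[C@H](OC(C)=O)CC/C(C)=C\[C@@H]2OC(=O)[C@H](C)[C@@]2(O)C=O | intermediate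
34 | allylchromium dichloride formed from 33 | Cl[Cr](Cl)CC1=C[C@](C)(C=CC1=O)[C@H](OC(C)=O)CC/C(C)=C\[C@@H]2OC(=O)[C@H](C)[C@@]2(O)C=O | intermediate
35 | ring-B-closed C9 alcohol with C11 methylene and C12 ketone (1S,2R,5Z,7S,8R,9R,10R,17R) | O[C@@H]1[C@H]2C(=C)C(=O)C=C[C@]2(C)[C@H](OC(C)=O)CC/C(C)=C\[C@@H]2OC(=O)[C@H](C)[C@]21O | intermediate
36 | C2,C9-diacetate with C11 methylene and C12 ketone (1S,2R,5Z,7S,8S,9R,10R,17R) | CC(=O)O[C@@H]1[C@H]2C(=C)C(=O)C=C[C@]2(C)[C@H](OC(C)=O)CC/C(C)=C\[C@@H]2OC(=O)[C@H](C)[C@]21O | intermediate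
37 | copper dienolate formed from 36 (C11=C12–O–Cu) | CC(=O)O[C@@H]1[C@H]2C(C)=C(O[Cu])C=C[C@]2(C)[C@H](OC(C)=O)CC/C(C)=C\[C@@H]2OC(=O)[C@H](C)[C@]21O | intermediate
38 | C11-methyl enone (1S,2R,5Z,7S,8S,9R,10S,11R,17R) | CC(=O)O[C@@H]1[C@H]2[C@@H](C)C(=O)C=C[C@]2(C)[C@H](OC(C)=O)CC/C(C)=C\[C@@H]2OC(=O)[C@H](C)[C@]21O | intermediate
39 | 12-epi alcohol (1S,2R,5Z,7S,8S,9R,10S,11R,12S,17R) | CC(=O)O[C@@H]1[C@H]2[C@@H](C)[C@@H](O)C=C[C@]2(C)[C@H](OC(C)=O)CC/C(C)=C\[C@@H]2OC(=O)[C@H](C)[C@]21O | intermediate
40 | C12 chloroacetate (1S,2R,5Z,7S,8S,9R,10S,11R,12R,17R) | CC(=O)O[C@@H]1[C@H]2[C@@H](C)[C@H](OC(=O)CCl)C=C[C@]2(C)[C@H](OC(C)=O)CC/C(C)=C\[C@@H]2OC(=O)[C@H](C)[C@]21O | intermediate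
41 | CNP0222085.1 (1S,2R,5Z,7S,8S,9R,10S,11R,12R,17R) | CC(=O)O[C@@H]1[C@H]2[C@@H](C)[C@H](O)C=C[C@]2(C)[C@H](OC(C)=O)CC/C(C)=C\[C@@H]2OC(=O)[C@H](C)[C@]21O | target

**Totals.** Total step count: 27. Longest linear sequence: 20 steps (steps 8 to 15, then 16 to 27).

**Steps most likely to fail**

Step 22. The allylchromium may react between molecules and give oligomers, may be protonated to a C11 methyl dienone without closing the ring, may add on the wrong face of C10 (cis fusion), or the hydroxy aldehyde may undergo α-ketol rearrangement on the Lewis-acidic trivalent chromium. The fallback sets out from 31 and returns at 35. Acetylation of the primary allylic alcohol (Ac2O, pyridine, 0 °C) would give the C20 allylic acetate F1. Pd(PPh3)4 (zerovalent palladium, catalytic) with InI (monovalent indium) in THF at high dilution would then ionise the acetate to a π-allylpalladium species and reduce it to an allylindium. That species adds to the C9 aldehyde through C10 in the same transposed sense, so ring B is closed by catalytic umpolung of an allylic ester in place of stoichiometric reduction of a bromide.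

Step 15. The reductive aldol may show poor facial selectivity at C8 and C17, the acidic C7 position may epimerise through the ketone enolate, or the ketone may be reduced before the enolate adds. The fallback sets out from 19 and returns at 25. Opening the epoxide with 2-bromopropanoic acid and Ti(OiPr)4 would give the bromo ester diol F2. Silylation with chlorotriethylsilane would give the silyl ether F3, and DMP oxidation the ketone F4. SmI2 (divalent samarium) in THF at −78 °C would then cleave the C–Br bond to an enolate of trivalent samarium, which closes ring C by an intramolecular Reformatsky reaction through a chelated transition state.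

Step 24. Hydride may also reduce the ring enone, or the enolate may be protonated on the wrong face or equilibrate to the more stable C11 epimer. The fallback sets out from 36 and returns at 38 without a new compound. Diimide, generated from dipotassium azodicarboxylate and acetic acid in CH2Cl2/MeOH, would transfer two hydrogens in a concerted syn addition to the exocyclic double bond from the open face, so no enolate is formed.

**Further compounds**

F1 | step 22 | C20 allylic acetate of 31 (1S,2R,5Z,7S,8S,17R) | CC(=O)OCC1=C[C@](C)(C=CC1=O)[C@H](OC(C)=O)CC/C(C)=C\[C@@H]2OC(=O)[C@H](C)[C@@]2(O)C=O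
F2 | step 15 | (2R,3S,4Z)-1,2-dihydroxy-5-iodohex-4-en-3-yl 2-bromopropanoate (both epimers at the CHBr carbon) | CC(Br)C(=O)O[C@@H](/C=C(/C)I)[C@H](O)CO
F3 | step 15 | (2R,3S,4Z)-2-hydroxy-5-iodo-1-(triethylsilyloxy)hex-4-en-3-yl 2-bromopropanoate | CC(Br)C(=O)O[C@@H](/C=C(/C)I)[C@H](O)CO[Si](CC)(CC)CC
F4 | step 15 | (3S,4Z)-5-iodo-2-oxo-1-(triethylsilyloxy)hex-4-en-3-yl 2-bromopropanoate | CC(Br)C(=O)O[C@@H](/C=C(/C)I)C(=O)CO[Si](CC)(CC)CC
F0 | step 24 | none | none
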